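Tgt comes slowly in these runs: zeta stood at 3.2% after 10.0 min, and eta at 5.5% after 20.0 min.

the same everywhere: Sbt 0.50 M; Kat 3.1 mM; Ptn2 3.8 mM
- eta: Ptn 0.30 M; Tsp 0.25 M; run made earlier
- zeta: Ptn 0.45 M; Tsp 0.25 M; run made earlier
- flask: Ptn 0.600 M; Tsp 0.250 M

| run | time / min | Tgt / % |
|---|---|---|
| eta | 20.0 | 5.5 |
| eta | 40.0 | 9.4 |
| eta | 60.0 | 13.0 |
| eta | 80.0 | 16.4 |
| eta | 120 | 21.8 |
| zeta | 10.0 | 3.2 |
| zeta | 25.0 | 8.3 |
| zeta | 50.0 | 13.6 |
| zeta | 80.0 | 18.9 |
| zeta | 120 | 25.7 |

(standard deviation of a reading: 0.5 percentage points)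

- steps thought possible: Ptn + Kat <-> Ptn.Kat; Sbt + Ptn.Kat <-> Imd; Imd -> Kat + Tgt; Kat + Ptn2 <-> Kat.Ptn2; Sbt + Tsp -> Sbt.Tsp

- apparent order in Ptn when 10% of the Sbt are converted (percent change of the rate of making Tgt for one percent more Ptn charged)
- factor on the rate of making Tgt when 10% of the Sbt are converted if Ptn is charged twice over

For whoever takes this flask over: it is charged with Sbt, Ptn, Tsp, Kat and Ptn2. From the first readings of eta and zeta I take an order in Ptn of n = 0.374, a rough reading, since the eta window is longer than the zeta window. Scaling zeta to this flask's Ptn gives the Tgt clock τ, the time in which making Tgt at its opening rate converts 10% of the Sbt charged: 28.1 min. Expect roughly that much Tgt in this flask about τ after the start. Don't read the conversion mark on Tgt, though: in this flask Tsp is charged at half the Sbt, and its step uses Sbt too, so read the mark on Sbt.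

My own reckoning commits to an order of 0.374 and a factor of 1.30 on doubling Ptn. The forecast, slightly different, gives 0.4 and 1.28, on the ground that “This indicates saturation in Ptn”.

The flask gives an order of 0.61 and a factor of 1.44.

    Ptn + Kat ⇌ Ptn.Kat (K = 13.0 M⁻¹, k = 0.260 M⁻¹ s⁻¹)
    Sbt + Ptn.Kat ⇌ Imd (K = 1.00 M⁻¹, k = 0.0680 M⁻¹ s⁻¹)
    Imd → Kat + Tgt (k = 16.0 s⁻¹)
    Kat + Ptn2 ⇌ Kat.Ptn2, settled at all times (K = 860 M⁻¹)
    Sbt + Tsp → Sbt.Tsp (k = 0.0280 M⁻¹ s⁻¹)

In this flask the Sbt reaches 10% conversion after 0.278 min, which is sooner than τ by a factor of 101. Reckoned at the pace of τ, that interval comes to 0.0989% of the Sbt charged as Tgt. At 0.0162 h in this flask the step from Sbt + Tsp to Sbt.Tsp still used Sbt 33 times as fast as the forward step from Sbt + Ptn.Kat to Imd.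

(The runs stem from a simulated flask on assumed constants; the scatter is artificial.)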